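## Structural features

The target is an achiral depside: two benzene rings joined by one aryl ester, in which the carbonyl carbon C7 on C1 of ring A is bound to the oxygen on C4' of ring B. Ring A carries methoxy groups on C2 and C4, a hydroxymethyl group on C3 between them, hydrogen on C5 and methyl on C6. Ring B is a 3-methylorsellinic acid with the carboxyl on C1', a free hydroxyl on C2', methyl groups on C3' and C6' and hydrogen on C5'. There is no stereocentre, so no stereochemical relationship has to be built or protected. The fragile groups are the depside ester (opened by hydroxide, alkoxide or amines), the salicylic acid of ring B (it decarboxylates when heated as the free acid) and the benzylic alcohol on C3, which is flanked by two methoxy groups and so ionizes in acid and can be hydrogenolysed. The real difficulty is the central ester: its acyl carbon lies between two ortho substituents (C2 methoxy, C6 methyl) and its phenol has an ortho methyl, so direct acylation is slow, and it must survive the release of a free acid and a free phenol on ring B while two phenolic oxygens on ring A end up methylated. The plan uses the fact that C1–C6 of ring A, with oxygen on C2 and C4, methyl on C6 and the carboxyl carbon on C1, is the pattern of an orsellinate, that is of a folded 3,5,7-trioxooctanoyl chain. The ring bond C1–C6 is then an aldol bond (C2 to C7 of the open chain), so ring A can be grown on an ester of ring B that is unhindered at the time it is made.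

## Logic of the disconnections

18 to 17. The hydroxymethyl group on C3 is traced back to a formyl group. The benzylic C–O bond is the group most at risk under hydrogen on palladium and under acid, so it is created last, and the aldehyde is what electrophilic substitution can deliver. The forward step needs a hydride that reduces the aldehyde but not the aryl ester or the carboxylate.

17 to 16. The O–CH2Ph bonds on the carboxyl oxygen and on O2' are cut. Both leave in one neutral, non-nucleophilic operation, which is the only safe way to free an acid and a phenol next to a depside ester. The forward step needs O-benzyl cleavage to be faster than reduction of the formyl group.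

16 to 15. The O2–CH3 and O4–CH3 bonds are cut. At this stage the two hydroxyls of ring A are the only free ones, because O2' is benzylated, so no selectivity between phenols is needed. The forward step needs alkylation of two hydrogen-bonded phenols without base-induced cleavage of the ester.

15 to 13. The C3–CHO bond is cut. C3 lies ortho to both hydroxyls of ring A and is the position an oxygen-directed formylation reaches; the tetraketide chain has no carbon there, so the branch must come after ring formation. The forward step needs C3 to win over C5 and ring A to win over ring B.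

13 to 11. The C1–C6 bond of ring A is cut (C2–C7 of the open chain). This removes a whole ring and turns the hindered, doubly ortho-substituted benzoate into a plain acyclic β-keto ester. The forward step needs the aldol closure to outrun the acyl substitutions that would expel the ring B phenoxide.

11 to 4 and 9, through 10. The acyl C–O4' bond is cut. It is formed by addition of a phenol to an acylketene under neutral thermal conditions, with no activated acid and no base. The gain is convergence: a six-carbon chain precursor and a ring B phenol. The forward step needs intermolecular capture of the ketene to compete with capture by the chain's own enol.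

4 to 2 and 3, and 2 to 1. The chain bonds C6–C7 and then C4–C5 are cut, each removing one acetyl unit. Both are enolate acylations at the terminus remote from the masked carboxyl, and they lead back to a bulk dioxinone. The forward steps need acylation on carbon at the terminal position only.

9 to 8, 7, 6 and 5. Here only protecting groups are cut: the temporary ether on O4', then both benzyl groups together, then the methyl ester. The order is set by reactivity: the unchelated 4-hydroxyl is alkylated first and selectively, which leaves the chelated 2-hydroxyl and the carboxyl to be benzylated in one operation. The forward steps need a temporary group on O4' that survives hydroxide and leaves without touching benzyl.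

## Other disconnections considered

Alternative 1: The cut removes C7 itself, breaking C1–C7 and C7–O4'. In the forward sense the ring A iodide A2 (3-iodo-2,6-dimethoxy-4-methylbenzaldehyde) would undergo oxidative addition to zerovalent palladium and insertion of carbon monoxide, and the aroylpalladium would be captured by the 4'-phenoxide of a ring B benzyl ester with its 2'-hydroxyl left free, giving the depside aldehyde A1.
- In its favour: ring A arrives with both methyl ethers and the formyl carbon in place, and the position of the iodine follows from the symmetry of the aldehyde that is iodinated. No protection of O2' is needed, because the chelated hydroxyl is the poorer nucleophile. Only hydrogenolysis of one benzyl ester and a borohydride reduction would remain.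
- Against it: the iodide and the aroylpalladium are each flanked by two ortho substituents, and the phenoxide is weakly nucleophilic with an ortho methyl. Acyl transfer would therefore be slow, leaving room for direct C–O coupling, loss of iodine or decarbonylation of the aldehyde.
- Comparison: on step economy and on regiochemical certainty at C3 this alternative is the better plan, roughly seven steps against twelve. On mechanism it puts all the risk into the one event the chosen plan avoids, the making of the hindered ester by acyl transfer. The end games are equal.

Alternative 2: The cut is inside ring B, at C3'–C4' and C1'–C6'. In the forward sense the bis(trimethylsilyl enol ether) A4 of benzyl 3-oxopentanoate would be acylated at its terminal carbon by the vinylogous acid chloride A5 under TiCl4. The central carbon would then add to the methoxy-bearing carbon with loss of methanol, in a formal [3+3] closure that aromatizes to the ring B diol ester A3.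
- In its favour: every substituent of ring B is fixed by the fragments, and the benzyl ester is obtained directly, with no saponification of a hindered ester and no re-esterification.
- Against it: it solves a problem that the commercial methyl ester 5 largely removes, and it leaves the depside bond and all of ring A untouched. A3 would still need three protecting-group steps to reach the phenol used here, and A4 and A5 each take two or three steps to make.
- Comparison: for ring B alone it equals the chosen plan in regiochemical certainty and is better in avoiding the ester exchange. In overall step count it is worse, and it is a supplement (it would serve Alternative 1 well) and not a competitor for the central bond.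

Alternative 3: The cut takes ring B apart into a diazo ketone A7 and the 1-propynyl ester A8 of the ring A acid, so that the depside oxygen is already on the alkyne. In the forward sense photochemical Wolff rearrangement of A7 forms C5'–C6' and gives a vinylketene. A [2+2] addition to A8 forms C2'–C3' and C4'–C5'. The cyclobutenone then opens, and a six-electron closure forms C1'–C2'; tautomerization gives the phenol A6.
- In its favour: the 2'-hydroxyl is born free and O4' acylated, so the two oxygens of ring B are told apart by construction. The hindered ester is again not made by acylation with a hindered acid. The C3 branch is carried as a silyl ether from the start, so no aldehyde is present at the end.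
- Against it: alkynyl esters are labile acyl donors and weak ketenophiles, since an acyloxy group is a poor donor compared with alkoxy or silyloxy. The regiochemistry of the [2+2] step rests on that weak donor, and both A7 and A8 are sensitive compounds that each need a multistep preparation.
- Comparison: it equals the chosen plan in avoiding hindered acylation and is better in protecting-group economy on ring B and in the certainty of the C3 branch. It is weaker in precedent for the substrate class and in step count, and it ends with a hydrogenolysis next to the same sensitive benzylic alcohol.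

Key step: step 8

Remark: lithium enolates, phenoxide salts and the metal-bound adducts of steps 1 and 2 are treated as activated forms of the reactants and are not numbered; the numbered non-isolated compounds are the neutral species 10, 12 and 14.

## Route

Step 1
Reactants: 1 2,2,6-trimethyl-4H-1,3-dioxin-4-one
Product: 2 2,2-dimethyl-6-(2-oxopropyl)-4H-1,3-dioxin-4-one
Conditions: 1 (2 equiv), LiN(SiMe3)2 (2 equiv), THF, −78 °C; AcCl (1 equiv), −78 °C; aq. NH4Cl
Reagents that add atoms: acetyl chloride, CC(=O)Cl
Why: Vinylogous Claisen-type C-acylation: the lithium dienolate of 1 attacks the acid chloride through its γ-carbon (the former 6-methyl group), and the second equivalent of dienolate deprotonates the more acidic product, which prevents a second acylation.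

Step 2
Reactants: 2 2,2-dimethyl-6-(2-oxopropyl)-4H-1,3-dioxin-4-one; 3 N-methoxy-N-methylacetamide
Product: 4 6-(2,4-dioxopentyl)-2,2-dimethyl-4H-1,3-dioxin-4-one
Conditions: LiN(iPr)2 (2.1 equiv), THF, −78 °C; 3 (1.1 equiv), −78 → −20 °C; aq. NH4Cl
Reagents that add atoms: none
Why: Dianion acylation (Claisen condensation with a Weinreb amide): the first equivalent of base removes the doubly activated methylene proton, the second the terminal methyl proton, and the more reactive terminal carbanion adds to 3; the chelated adduct collapses only on work-up, so the 1,3-diketone is not acylated again.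

Step 3
Reactants: 5 methyl 2,4-dihydroxy-3,6-dimethylbenzoate
Product: 6 methyl 2-hydroxy-4-[(4-methoxyphenyl)methoxy]-3,6-dimethylbenzoate
Conditions: 4-methoxybenzyl chloride (1.05 equiv), K2CO3, DMF, rt
Reagents that add atoms: 4-methoxybenzyl chloride, COc1ccc(CCl)cc1
Why: Williamson etherification; the 2-hydroxyl is held in a hydrogen bond to the ester carbonyl and flanked by two substituents, so one equivalent of halide at room temperature alkylates only the 4-hydroxyl.

Step 4
Reactants: 6 methyl 2-hydroxy-4-[(4-methoxyphenyl)methoxy]-3,6-dimethylbenzoate
Product: 7 2-hydroxy-4-[(4-methoxyphenyl)methoxy]-3,6-dimethylbenzoic acid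
Conditions: KOH, DMSO/H2O, 80 °C; then cold 1 M HCl to pH 3
Reagents that add atoms: potassium hydroxide, [K+].[OH-]
Why: Saponification of a hindered ester; hydroxide in aqueous DMSO is reactive enough for the doubly ortho-substituted ester, the 4-methoxybenzyl ether is inert to base, and the product stays a carboxylate until a cold acidification, which avoids decarboxylation.

Step 5
Reactants: 7 2-hydroxy-4-[(4-methoxyphenyl)methoxy]-3,6-dimethylbenzoic acid
Product: 8 benzyl 2-(benzyloxy)-4-[(4-methoxyphenyl)methoxy]-3,6-dimethylbenzoate
Conditions: BnBr (2.5 equiv), K2CO3, nBu4NI (cat.), DMF, rt → 60 °C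
Reagents that add atoms: benzyl bromide, BrCc1ccccc1
Why: Double O-alkylation in one operation: the carboxylate is benzylated first (SN2 esterification, insensitive to hindrance at the acyl carbon) and the chelated 2-hydroxyl follows on warming (Williamson etherification).

Step 6
Reactants: 8 benzyl 2-(benzyloxy)-4-[(4-methoxyphenyl)methoxy]-3,6-dimethylbenzoate
Product: 9 benzyl 2-(benzyloxy)-4-hydroxy-3,6-dimethylbenzoate
Conditions: TFA (10% v/v), Et3SiH (3 equiv), CH2Cl2, 0 °C
Reagents that add atoms: none
Why: Acidolysis of the 4-methoxybenzyl aryl ether; the stabilized benzylic cation leaves in dilute TFA at 0 °C and is reduced by the silane, while the unsubstituted benzyl ether and the benzyl ester need far stronger acid.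

Step 7
Reactants: 4 6-(2,4-dioxopentyl)-2,2-dimethyl-4H-1,3-dioxin-4-one; 9 benzyl 2-(benzyloxy)-4-hydroxy-3,6-dimethylbenzoate
Product: 11 benzyl 2-(benzyloxy)-3,6-dimethyl-4-[(3,5,7-trioxooctanoyl)oxy]benzoate, via acylketene 10 (not isolated)
Conditions: 4 (1.3 equiv), toluene, 110 °C; concentrate, use crude
Reagents that add atoms: none
Why: Thermal retro-hetero-Diels–Alder fragmentation of the dioxinone releases acetone and the acylketene 10, and the only free hydroxyl of 9 adds across the ketene (acylketene capture, the standard acetoacetylation chemistry of dioxinones). No base or activating agent is present, so the later hindered ester is formed as an ordinary acyclic ester; the slight excess of 4 offsets ketene lost to capture by its own enol.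

Step 8
Reactants: 11 benzyl 2-(benzyloxy)-3,6-dimethyl-4-[(3,5,7-trioxooctanoyl)oxy]benzoate
Product: 13 benzyl 2-(benzyloxy)-4-[(2,4-dihydroxy-6-methylbenzoyl)oxy]-3,6-dimethylbenzoate, via aldol adduct 12 (not isolated)
Conditions: Et3N (0.5 equiv), CH2Cl2, 0 °C → rt; then TFA, rt
Reagents that add atoms: none
Why: The amine reversibly enolizes the methylene groups of 11; only the C2 enolate, flanked by the aryl ester and the C3 ketone, can reach a ketone through a six-membered transition state, and it adds to the C7 methyl ketone to give the cyclic aldol 12. This is the aldol mode of polyketide folding, the known cyclization of 3,5,7-triketo esters to resorcylate esters (intramolecular aldol condensation followed by aromatization). The ring closes in the favoured 6-(enolendo)-exo-trig mode. Acid then removes the tertiary hydroxyl as water and the C3 and C5 carbonyls enolize, so that chain carbons C2–C7 become C1–C6 of an aromatic ring, which makes the sequence irreversible. The two stereocentres of 12 are transient and are erased, so no stereocontrol is needed. The selectivity required is the C2-to-C7 aldol over the two closures that expel the ring B phenoxide: attack of the C5 enol oxygen on the ester carbon, which gives a pyranone, and Claisen attack of C6 on the ester. It is secured by a weak, non-nucleophilic amine in an aprotic solvent at low temperature, where addition to the free ketone should be faster than substitution at the ester, and by adding acid only after the aldol is complete, since acid on the open chain would favour the pyranone. The benzyl ether and the benzyl ester are inert to both reagents.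

Step 9
Reactants: 13 benzyl 2-(benzyloxy)-4-[(2,4-dihydroxy-6-methylbenzoyl)oxy]-3,6-dimethylbenzoate
Product: 15 benzyl 2-(benzyloxy)-4-[(3-formyl-2,4-dihydroxy-6-methylbenzoyl)oxy]-3,6-dimethylbenzoate, via chloro(methoxy)methyl arene 14 (not isolated)
Conditions: Cl2CHOMe (1.2 equiv), TiCl4 (3 equiv), CH2Cl2, −78 → −20 °C; then ice/1 M HCl
Reagents that add atoms: dichloromethyl methyl ether, COC(Cl)Cl; water, O
Why: Rieche formylation: titanium bound to the phenolic oxygens of ring A delivers the chloro(methoxy)methyl cation ortho to oxygen, C3 is ortho to both hydroxyls, and hydrolysis of 14 on work-up gives the aldehyde. Ring B carries an ester and only acylated or benzylated oxygens and is far less nucleophilic than the free resorcinol ring A; the low temperature is chosen to spare the 2'-O-benzyl ether.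

Step 10
Reactants: 15 benzyl 2-(benzyloxy)-4-[(3-formyl-2,4-dihydroxy-6-methylbenzoyl)oxy]-3,6-dimethylbenzoate
Product: 16 benzyl 2-(benzyloxy)-4-[(3-formyl-2,4-dimethoxy-6-methylbenzoyl)oxy]-3,6-dimethylbenzoate
Conditions: MeI (5 equiv), K2CO3, DMF, rt → 40 °C
Reagents that add atoms: iodomethane, CI
Why: Williamson methylation of the two phenols of ring A, the only free hydroxyls in 15; both are acidified by the ortho formyl group and are alkylated under carbonate in DMF, without the hydroxide or alkoxide to which the depside ester is sensitive.

Step 11
Reactants: 16 benzyl 2-(benzyloxy)-4-[(3-formyl-2,4-dimethoxy-6-methylbenzoyl)oxy]-3,6-dimethylbenzoate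
Product: 17 4-[(3-formyl-2,4-dimethoxy-6-methylbenzoyl)oxy]-2-hydroxy-3,6-dimethylbenzoic acid
Conditions: H2 (1 atm), 10% Pd/C, EtOAc, rt
Reagents that add atoms: none
Why: Catalytic hydrogenolysis of the benzyl ester and the benzyl aryl ether frees the acid and the 2'-phenol under neutral, non-nucleophilic conditions that leave the depside ester intact. In ethyl acetate at atmospheric pressure O-benzyl cleavage should be faster than reduction of the hindered aryl aldehyde, and any aldehyde reduced to the alcohol only anticipates step 12.

Step 12
Reactants: 17 4-[(3-formyl-2,4-dimethoxy-6-methylbenzoyl)oxy]-2-hydroxy-3,6-dimethylbenzoic acid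
Product: 18 4-{[3-(hydroxymethyl)-2,4-dimethoxy-6-methylbenzoyl]oxy}-2-hydroxy-3,6-dimethylbenzoic acid
Conditions: NaBH4 (3 equiv), THF/MeOH 4:1, 0 °C; then cold 1 M HCl to pH 3
Reagents that add atoms: none
Why: Borohydride reduction of the aldehyde to the primary alcohol; the carboxylate and phenoxide formed in the flask are not reduced, and the doubly ortho-substituted aryl ester reacts far more slowly than the aldehyde at 0 °C.

## Compound list

1 | 2,2,6-trimethyl-4H-1,3-dioxin-4-one | CC1=CC(=O)OC(C)(C)O1 | starting material
2 | 2,2-dimethyl-6-(2-oxopropyl)-4H-1,3-dioxin-4-one | CC(=O)CC1=CC(=O)OC(C)(C)O1 | intermediate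
3 | N-methoxy-N-methylacetamide | CC(=O)N(C)OC | starting material
4 | 6-(2,4-dioxopentyl)-2,2-dimethyl-4H-1,3-dioxin-4-one | CC(=O)CC(=O)CC1=CC(=O)OC(C)(C)O1 | intermediate
5 | methyl 2,4-dihydroxy-3,6-dimethylbenzoate | COC(=O)c1c(C)cc(O)c(C)c1O | starting material
6 | methyl 2-hydroxy-4-[(4-methoxyphenyl)methoxy]-3,6-dimethylbenzoate | COC(=O)c1c(C)cc(OCc2ccc(OC)cc2)c(C)c1O | intermediate
7 | 2-hydroxy-4-[(4-methoxyphenyl)methoxy]-3,6-dimethylbenzoic acid | OC(=O)c1c(C)cc(OCc2ccc(OC)cc2)c(C)c1O | intermediate
8 | benzyl 2-(benzyloxy)-4-[(4-methoxyphenyl)methoxy]-3,6-dimethylbenzoate | COc1ccc(COc2cc(C)c(C(=O)OCc3ccccc3)c(OCc3ccccc3)c2C)cc1 | intermediate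
9 | benzyl 2-(benzyloxy)-4-hydroxy-3,6-dimethylbenzoate | Cc1cc(O)c(C)c(OCc2ccccc2)c1C(=O)OCc1ccccc1 | intermediate
10 | 3,5,7-trioxooct-1-en-1-one (acylketene) | CC(=O)CC(=O)CC(=O)C=C=O | intermediate (not isolated)
11 | benzyl 2-(benzyloxy)-3,6-dimethyl-4-[(3,5,7-trioxooctanoyl)oxy]benzoate | CC(=O)CC(=O)CC(=O)CC(=O)Oc1cc(C)c(C(=O)OCc2ccccc2)c(OCc2ccccc2)c1C | intermediate
12 | benzyl 2-(benzyloxy)-4-{[(2-hydroxy-2-methyl-4,6-dioxocyclohexyl)carbonyl]oxy}-3,6-dimethylbenzoate (mixture of stereoisomers, erased on aromatization) | CC1(O)CC(=O)CC(=O)C1C(=O)Oc1cc(C)c(C(=O)OCc2ccccc2)c(OCc2ccccc2)c1C | intermediate (not isolated)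
13 | benzyl 2-(benzyloxy)-4-[(2,4-dihydroxy-6-methylbenzoyl)oxy]-3,6-dimethylbenzoate | Cc1cc(O)cc(O)c1C(=O)Oc1cc(C)c(C(=O)OCc2ccccc2)c(OCc2ccccc2)c1C | intermediate
14 | benzyl 2-(benzyloxy)-4-({3-[chloro(methoxy)methyl]-2,4-dihydroxy-6-methylbenzoyl}oxy)-3,6-dimethylbenzoate (racemic) | COC(Cl)c1c(O)cc(C)c(C(=O)Oc2cc(C)c(C(=O)OCc3ccccc3)c(OCc3ccccc3)c2C)c1O | intermediate (not isolated)
15 | benzyl 2-(benzyloxy)-4-[(3-formyl-2,4-dihydroxy-6-methylbenzoyl)oxy]-3,6-dimethylbenzoate | O=Cc1c(O)cc(C)c(C(=O)Oc2cc(C)c(C(=O)OCc3ccccc3)c(OCc3ccccc3)c2C)c1O | intermediate
16 | benzyl 2-(benzyloxy)-4-[(3-formyl-2,4-dimethoxy-6-methylbenzoyl)oxy]-3,6-dimethylbenzoate | COc1cc(C)c(C(=O)Oc2cc(C)c(C(=O)OCc3ccccc3)c(OCc3ccccc3)c2C)c(OC)c1C=O | intermediate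
17 | 4-[(3-formyl-2,4-dimethoxy-6-methylbenzoyl)oxy]-2-hydroxy-3,6-dimethylbenzoic acid | COc1cc(C)c(C(=O)Oc2cc(C)c(C(=O)O)c(O)c2C)c(OC)c1C=O | intermediate
18 | 4-{[3-(hydroxymethyl)-2,4-dimethoxy-6-methylbenzoyl]oxy}-2-hydroxy-3,6-dimethylbenzoic acid | COc1cc(C)c(C(=O)Oc2cc(C)c(C(=O)O)c(O)c2C)c(OC)c1CO | target

## Step count and least certain steps

Total: 12 steps. Longest linear sequence: 10 steps (5 to 18 through steps 3–12); the chain branch (steps 1, 2) joins at step 7.

Step 8 (key step). The likely failure is expulsion of the ring B phenoxide by acyl substitution, either by the C5 enol oxygen or by C6, in competition with the aldol closure. An aryloxide is a much better leaving group than the alkoxide of the usual alkyl triketo esters. The fallback closes the same aldol bond before the phenol is attached. It sets out from 4: triethylamine in CH2Cl2 should cyclize and aromatize the diketo-dioxinone itself, where the ester oxygen is tied into the acetonide ring and cannot leave, to give 7-hydroxy-2,2,5-trimethyl-4H-1,3-benzodioxin-4-one F1. Irradiation of F1 at about 300 nm in CH2Cl2, added slowly to an excess of 9, would open the acetonide to an ortho-quinone ketene that the hydroxyl of 9 captures. The route is rejoined at 13.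

Step 7. The likely failure is capture of the acylketene by the enol of its own 1,3-diketone, or ketene self-condensation, outrunning addition of the ortho-substituted, electron-poor phenol. The fallback is the classical depside condensation and sets out from 9. Commercial methyl 2,4-dihydroxy-6-methylbenzoate F2 would be allylated on the unchelated 4-hydroxyl (allyl bromide, K2CO3, acetone) to methyl 2-hydroxy-6-methyl-4-(prop-2-en-1-yloxy)benzoate F3. Saponification (KOH, aqueous DMSO) would give 2-hydroxy-6-methyl-4-(prop-2-en-1-yloxy)benzoic acid F4. Condensation of F4 with 9 by trifluoroacetic anhydride in toluene, a mixed-anhydride acylation helped by the free ortho hydroxyl, would give the depside allyl ether benzyl 2-(benzyloxy)-4-{[2-hydroxy-6-methyl-4-(prop-2-en-1-yloxy)benzoyl]oxy}-3,6-dimethylbenzoate F5. Deallylation with Pd(PPh3)4 and morpholine returns to the route at 13.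

Step 9. The likely failures are electrophilic attack at C5 in place of C3, since both positions are activated by the two hydroxyls, and titanium-assisted loss of the chelated 2'-O-benzyl group. The fallback makes a single phenol the directing element and sets out from 13. Methylation of the unchelated 4-hydroxyl alone (MeI 1.1 equiv, K2CO3, acetone, rt) would give benzyl 2-(benzyloxy)-4-[(2-hydroxy-4-methoxy-6-methylbenzoyl)oxy]-3,6-dimethylbenzoate F6. Magnesium-mediated ortho-formylation (MgCl2, Et3N, paraformaldehyde, MeCN, reflux; Casnati–Skattebøl) uses no strong Lewis acid and delivers only ortho to the remaining phenol, where C3 is the one open position. It would give benzyl 2-(benzyloxy)-4-[(3-formyl-2-hydroxy-4-methoxy-6-methylbenzoyl)oxy]-3,6-dimethylbenzoate F7. Methylation of the 2-hydroxyl (MeI, K2CO3, DMF) rejoins the route at 16, bypassing 15.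

Step 11. The likely failure is reduction of the formyl group on the palladium surface, to hydroxymethyl and on to methyl, during the slower cleavage of the hindered 2'-O-benzyl ether. The fallback removes the benzyl groups without hydrogen. It sets out from 16: BCl3 with pentamethylbenzene as cation scavenger in CH2Cl2 at −78 °C should cleave the benzyl aryl ether and the benzyl ester while the aryl methyl ethers persist at that temperature. It arrives directly at 17 with no new compound.

Step 4. The likely failures are slow hydrolysis, because the neighbouring phenoxide deactivates the doubly ortho-substituted ester, and decarboxylation of the electron-rich salicylic acid if the reaction is forced or acidified warm. The fallback changes the order so that no free salicylic acid is made, and sets out from 6. Benzylation of the 2-hydroxyl (BnBr, K2CO3, DMF, 60 °C) would give methyl 2-(benzyloxy)-4-[(4-methoxyphenyl)methoxy]-3,6-dimethylbenzoate F8. Hydrolysis of this fully etherified ester (KOH, aqueous DMSO, 90 °C) would give 2-(benzyloxy)-4-[(4-methoxyphenyl)methoxy]-3,6-dimethylbenzoic acid F9, which does not decarboxylate. Benzylation of the carboxylate (BnBr, K2CO3, DMF) rejoins the route at 8, at the cost of one more step.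

## Further compounds

F1 | step 8 | 7-hydroxy-2,2,5-trimethyl-4H-1,3-benzodioxin-4-one | Cc1cc(O)cc2OC(C)(C)OC(=O)c12
F2 | step 7 | methyl 2,4-dihydroxy-6-methylbenzoate | COC(=O)c1c(C)cc(O)cc1O
F3 | step 7 | methyl 2-hydroxy-6-methyl-4-(prop-2-en-1-yloxy)benzoate | COC(=O)c1c(C)cc(OCC=C)cc1O
F4 | step 7 | 2-hydroxy-6-methyl-4-(prop-2-en-1-yloxy)benzoic acid | OC(=O)c1c(C)cc(OCC=C)cc1O
F5 | step 7 | benzyl 2-(benzyloxy)-4-{[2-hydroxy-6-methyl-4-(prop-2-en-1-yloxy)benzoyl]oxy}-3,6-dimethylbenzoate | C=CCOc1cc(C)c(C(=O)Oc2cc(C)c(C(=O)OCc3ccccc3)c(OCc3ccccc3)c2C)c(O)c1
F6 | step 9 | benzyl 2-(benzyloxy)-4-[(2-hydroxy-4-methoxy-6-methylbenzoyl)oxy]-3,6-dimethylbenzoate | COc1cc(C)c(C(=O)Oc2cc(C)c(C(=O)OCc3ccccc3)c(OCc3ccccc3)c2C)c(O)c1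
F7 | step 9 | benzyl 2-(benzyloxy)-4-[(3-formyl-2-hydroxy-4-methoxy-6-methylbenzoyl)oxy]-3,6-dimethylbenzoate | COc1cc(C)c(C(=O)Oc2cc(C)c(C(=O)OCc3ccccc3)c(OCc3ccccc3)c2C)c(O)c1C=O
F0 | step 11 | none | none
F8 | step 4 | methyl 2-(benzyloxy)-4-[(4-methoxyphenyl)methoxy]-3,6-dimethylbenzoate | COC(=O)c1c(C)cc(OCc2ccc(OC)cc2)c(C)c1OCc1ccccc1
F9 | step 4 | 2-(benzyloxy)-4-[(4-methoxyphenyl)methoxy]-3,6-dimethylbenzoic acid | OC(=O)c1c(C)cc(OCc2ccc(OC)cc2)c(C)c1OCc1ccccc1
A1 | alternative 1 | benzyl 4-[(3-formyl-2,4-dimethoxy-6-methylbenzoyl)oxy]-2-hydroxy-3,6-dimethylbenzoate | COc1cc(C)c(C(=O)Oc2cc(C)c(C(=O)OCc3ccccc3)c(O)c2C)c(OC)c1C=O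
A2 | alternative 1 | 3-iodo-2,6-dimethoxy-4-methylbenzaldehyde | COc1cc(C)c(I)c(OC)c1C=O
A3 | alternative 2 | benzyl 2,4-dihydroxy-3,6-dimethylbenzoate | Cc1cc(O)c(C)c(O)c1C(=O)OCc1ccccc1
A4 | alternative 2 | 1-(benzyloxy)-1,3-bis(trimethylsilyloxy)penta-1,3-diene (mixture of geometric isomers) | CC=C(O[Si](C)(C)C)C=C(O[Si](C)(C)C)OCc1ccccc1
A5 | alternative 2 | (2E)-3-methoxybut-2-enoyl chloride | CO/C(C)=C/C(Cl)=O
A6 | alternative 3 | benzyl 4-{[2,4-dimethoxy-6-methyl-3-({[tri(propan-2-yl)silyl]oxy}methyl)benzoyl]oxy}-2-hydroxy-3,6-dimethylbenzoate | COc1cc(C)c(C(=O)Oc2cc(C)c(C(=O)OCc3ccccc3)c(O)c2C)c(OC)c1CO[Si](C(C)C)(C(C)C)C(C)C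
A7 | alternative 3 | benzyl (2E)-5-diazo-3-methyl-4-oxopent-2-enoate | [N-]=[N+]=CC(=O)/C(C)=C/C(=O)OCc1ccccc1
A8 | alternative 3 | prop-1-yn-1-yl 2,4-dimethoxy-6-methyl-3-({[tri(propan-2-yl)silyl]oxy}methyl)benzoate | CC#COC(=O)c1c(C)cc(OC)c(CO[Si](C(C)C)(C(C)C)C(C)C)c1OC
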